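I choose to count what is left in this flask, not what is made.

- ochre: left-handed substrate 0.80 M; right-handed substrate 0.80 M; reagent 1.2 equiv; catalyst 15 mol%; added ligand 260 mM; the very flask that is asked about, followed so far
- flask: left-handed substrate 0.80 M; reagent 1.20 equiv; catalyst 15 mol%; added ligand 260 mM; right-handed substrate 0.80 M

ochre run (percent of the left-handed substrate and right-handed substrate together charged)

| time / min | left-handed product / % |
|---|---|
| 0.333 | 24.9 |
| 1.00 | 34.1 |
| 2.00 | 37.8 |
| 3.00 | 38.1 |
| 4.00 | 38.0 |

(scatter of a reading: 0.5 percentage points)

- catalyst is single-handed; left-handed substrate and right-handed substrate are mirror images of each other, charged as a racemate, each of them at the stated concentration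
- the numbers in the tables scatter by 0.5 percentage points (one standard deviation)
- no earlier run changes the charge of catalyst; that part of a forecast is a guess
- no earlier run changes the charge of reagent; that part of a forecast is a guess

1. apparent order in catalyst when 30% of the left-handed substrate and right-handed substrate together are converted (percent change of the rate of making left-handed product for one percent more catalyst charged)
2. apparent order in reagent when 30% of the left-handed substrate and right-handed substrate together are converted (percent change of the rate of making left-handed product for one percent more reagent charged)

The ochre run is the asked flask, followed so far. Its reagent, at 1.20 equiv, exceeds the left-handed substrate. Yet the left-handed product stops near 38.0%, below the 50.0% that this substrate can give.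

The two numbers fit if the single-handed catalyst also lets the right-handed substrate take reagent, more slowly. That would be a kinetic resolution. The two substrates are charged equally, so the equivalents over 2 give 60.0%. I call this the reach: the share of both substrates together that the reagent charge can convert, one reagent each. If the plateau marks the end of the limiting reagent, the unseen right-handed product holds the remaining 22 percentage points.

Now the orders. At 30% conversion, the reagent charge minus what is spent, one reagent each, is 50.0% of the charge. At fixed conversion the amount spent stays the same, so one percent more charge is a larger percentage of the remainder. If the rate is first order in reagent, I commit to an order of 2.00. For the catalyst, which no run varies, I guess 1.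

The forecast, saying “One run cannot separate these readings”, gave 1.5 for catalyst (0.7 to 4.5) and 1 for reagent (0 to 3), which differs from my two numbers.

The flask gives 1.2 for catalyst and 2.5 for reagent, and both stand above my reckoning.

    reagent ⇌ dormant form (K = 0.414, k = 0.0608 s⁻¹)
    reagent + catalyst + left-handed substrate → catalyst + left-handed product (k = 0.825 M⁻² s⁻¹)
    catalyst + added ligand ⇌ idle complex (K = 1.50 M⁻¹, k = 0.108 M⁻¹ s⁻¹)
    reagent + catalyst + right-handed substrate → catalyst + right-handed product (k = 0.313 M⁻² s⁻¹)

At 20.0 min the reagent stands at 0%, and the two products sum to 60.0%, which is the reach of 60.0%. At 0.160 min the left-handed substrate has a half-life of 0.39 min by its own step, shorter than the 1.0 min of the right-handed substrate, and the reach ends split as 38.6% left-handed product and 21.4% right-handed product.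

The earlier runs and the new flask were generated by integration for an exercise; noise was put on by code.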